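**Assumption:** the target has no stereocentre (it is achiral), so there is no enantiomer to select; the structure as drawn is made.

## Retrosynthetic overview

1. Target 12 ⇐ BBr3 O-demethylation of guaiacol-type methyl ether 10.
2. 10 ⇐ regioselective bromination (para to OMe) of monobromo sulfone 9.
3. 9 ⇐ C–S bond: methanesulfinate 7 adds to the p-quinone methide released from benzylic ammonium salt 6, which is the methiodide of Mannich base 5.
4. Key C–C disconnection (aryl–CH2): 5 ⇐ para-selective phenolic Mannich reaction of 2-bromo-6-methoxyphenol 1 with formaldehyde 2 and dimethylamine 3.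
5. Rings: the only ring is the benzene ring, which comes in with 1; no ring is formed.

## Route

Step 1
Reactants: 1 2-bromo-6-methoxyphenol; 2 formaldehyde (37% aq.); 3 dimethylamine (40% aq.)
Product: 5 2-bromo-4-[(dimethylamino)methyl]-6-methoxyphenol, via (dimethylamino)methanol 4 (not isolated)
Conditions: 2 (1.5 equiv), 3 (2 equiv), EtOH, rt → reflux, 8–12 h
Reagents that add atoms: formaldehyde (2), C=O; dimethylamine (3), CNC
Why: Phenolic Mannich reaction (aminomethylation): both ortho positions of the phenol are blocked (Br, OMe), so the Mannich electrophile 4 formed in situ from 2 and 3 attacks the para position and forms the only new C–C bond of the route, with water as the sole by-product and no stereocentre created.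

Step 2
Reactants: 5 2-bromo-4-[(dimethylamino)methyl]-6-methoxyphenol
Product: 6 1-(3-bromo-4-hydroxy-5-methoxyphenyl)-N,N,N-trimethylmethanaminium iodide
Conditions: MeI (1.5 equiv), acetone, 0 °C → rt; filter the precipitated salt
Reagents that add atoms: iodomethane, CI
Why: Menshutkin quaternisation: without added base the tertiary amine is far more nucleophilic than the phenol, and the salt crystallises from acetone, which also purifies the material.

Step 3
Reactants: 6 1-(3-bromo-4-hydroxy-5-methoxyphenyl)-N,N,N-trimethylmethanaminium iodide; 7 sodium methanesulfinate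
Product: 9 2-bromo-6-methoxy-4-[(methylsulfonyl)methyl]phenol, via 2-bromo-6-methoxy-4-methylidenecyclohexa-2,5-dien-1-one 8 (not isolated)
Conditions: 7 (3 equiv), cat. NaHCO3, DMF–H2O (4:1), 80 °C, N2; then dilute HCl work-up
Reagents that add atoms: sodium methanesulfinate (7), CS(=O)[O-].[Na+]
Why: Elimination–addition: 1,6-elimination of trimethylamine from the para-hydroxybenzyl ammonium salt gives p-quinone methide 8, to which the soft sulfinate adds through sulfur (1,6-conjugate addition, S-alkylation of a sulfinate), rearomatising to the benzyl sulfone.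

Step 4
Reactants: 9 2-bromo-6-methoxy-4-[(methylsulfonyl)methyl]phenol
Product: 10 2,3-dibromo-6-methoxy-4-[(methylsulfonyl)methyl]phenol
Conditions: Br2 (1.05 equiv), cat. Fe powder, AcOH, rt → 50 °C, dark
Reagents that add atoms: bromine, BrBr
Why: Electrophilic aromatic bromination: the ortho and para positions of the OH are all occupied, so the methoxy group directs bromine to its free para position (next to the existing Br), the same pattern as in the bromination of 5-bromovanillin to 5,6-dibromovanillin.

Step 5
Reactants: 10 2,3-dibromo-6-methoxy-4-[(methylsulfonyl)methyl]phenol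
Product: 12 3,4-dibromo-5-[(methylsulfonyl)methyl]benzene-1,2-diol, via 2,4,5-tribromo-6-[(methylsulfonyl)methyl]-1,3,2-benzodioxaborole 11 (not isolated)
Conditions: BBr3 (3 equiv), CH2Cl2, −78 °C → rt; then H2O, 0 °C
Reagents that add atoms: none
Why: Lewis-acid ether cleavage (BBr3 demethylation): the free ortho OH anchors boron and the methyl ether is cleaved to cyclic bromoborate 11, which is hydrolysed on work-up to the catechol, while the sulfone and aryl bromides are inert.

## Compound list

1 | 2-bromo-6-methoxyphenol | COc1cccc(Br)c1O | starting material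
2 | formaldehyde | C=O | starting material
3 | dimethylamine | CNC | starting material
4 | (dimethylamino)methanol | CN(C)CO | intermediate
5 | 2-bromo-4-[(dimethylamino)methyl]-6-methoxyphenol | CN(C)Cc1cc(Br)c(O)c(OC)c1 | intermediate
6 | 1-(3-bromo-4-hydroxy-5-methoxyphenyl)-N,N,N-trimethylmethanaminium iodide | C[N+](C)(C)Cc1cc(Br)c(O)c(OC)c1.[I-] | intermediate
7 | sodium methanesulfinate | CS(=O)[O-].[Na+] | starting material
8 | 2-bromo-6-methoxy-4-methylidenecyclohexa-2,5-dien-1-one | C=C1C=C(Br)C(=O)C(OC)=C1 | intermediate
9 | 2-bromo-6-methoxy-4-[(methylsulfonyl)methyl]phenol | COc1cc(CS(C)(=O)=O)cc(Br)c1O | intermediate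
10 | 2,3-dibromo-6-methoxy-4-[(methylsulfonyl)methyl]phenol | COc1cc(CS(C)(=O)=O)c(Br)c(Br)c1O | intermediate
11 | 2,4,5-tribromo-6-[(methylsulfonyl)methyl]-1,3,2-benzodioxaborole | CS(=O)(=O)Cc1cc2OB(Br)Oc2c(Br)c1Br | intermediate
12 | 3,4-dibromo-5-[(methylsulfonyl)methyl]benzene-1,2-diol (2,3-dibromo-4,5-dihydroxybenzyl methyl sulfone) | CS(=O)(=O)Cc1cc(O)c(O)c(Br)c1Br | target

## Summary

Total step count: 5. Longest linear sequence: 5 steps (1 → 5 → 6 → 9 → 10 → 12).

Steps most likely to fail, each with a fallback:

- **Step 1 (para-Mannich on a bromophenol; risk of slow reaction or diarylmethane formation).** The fallback sets out from 1 and comes back at 9. Treat 1 with aqueous NaOH and 37% formaldehyde 2 at rt–40 °C. This is a Lederer–Manasse hydroxymethylation, an aldol-type addition of the phenoxide to formaldehyde, and goes para because both ortho positions are blocked. It gives 2-bromo-4-(hydroxymethyl)-6-methoxyphenol F1. Heat this benzylic alcohol with sodium methanesulfinate 7 in AcOH–H2O at 80–90 °C. Acid-promoted loss of water gives quinone methide 8, which is trapped by the sulfinate to give sulfone 9 directly, bypassing 5 and 6.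

- **Step 3 (sulfinate substitution; risk of quinone methide oligomerisation or competing N-demethylation of the ammonium salt).** The fallback sets out from 6 and comes back at 9. Treat 6 with sodium thiomethoxide in MeOH at rt–50 °C. The much more nucleophilic thiolate captures quinone methide 8 cleanly and gives 2-bromo-6-methoxy-4-[(methylsulfanyl)methyl]phenol F2. Oxidise this sulfide with H2O2 and catalytic Na2WO4 (or Oxone in MeOH–H2O, 0 °C → rt) to sulfone 9.

- **Step 4 (regioselectivity of the second bromination, or over-bromination of the free phenol).** The fallback sets out from 9 and comes back at 10. Acetylate the phenol (Ac2O, pyridine, rt) to 2-bromo-6-methoxy-4-[(methylsulfonyl)methyl]phenyl acetate F3. The acetoxy group is only a weak director and tempers the ring, so OMe alone controls the position. Brominate with Br2 and catalytic Fe in AcOH at 50 °C, para to OMe, to give 2,3-dibromo-6-methoxy-4-[(methylsulfonyl)methyl]phenyl acetate F4. Remove the acetate with catalytic K2CO3 in MeOH at rt to return to 10.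

## Further compounds

F1 | step 1 | 2-bromo-4-(hydroxymethyl)-6-methoxyphenol | COc1cc(CO)cc(Br)c1O
F2 | step 3 | 2-bromo-6-methoxy-4-[(methylsulfanyl)methyl]phenol | COc1cc(CSC)cc(Br)c1O
F3 | step 4 | 2-bromo-6-methoxy-4-[(methylsulfonyl)methyl]phenyl acetate | COc1cc(CS(C)(=O)=O)cc(Br)c1OC(C)=O
F4 | step 4 | 2,3-dibromo-6-methoxy-4-[(methylsulfonyl)methyl]phenyl acetate | COc1cc(CS(C)(=O)=O)c(Br)c(Br)c1OC(C)=O
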